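An easy step first: the green run at 25.0 h holds 72.8% target and 26.7% starting material, so the target is what the starting material becomes. Its loss can be read as second order in starting material, the limiting reagent, and coupling partner, and the target then follows from a turnover clock: the rate constant K, in fractions of charge per hour, times the hours.

| setting | grey | green | amber | red | Monday's | Saturday's | Friday's | Tuesday's |
|---|---|---|---|---|---|---|---|---|
| starting material | 0.010 M | 0.010 M | 0.010 M | 0.015 M | 0.010 M | 0.010 M | 0.010 M | 0.010 M |
| coupling partner | 1.1 equiv | 1.1 equiv | 1.1 equiv | 1.1 equiv | 1.10 equiv | 1.10 equiv | 1.10 equiv | 1.10 equiv (fed, over 5.0 h) |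
| second substrate | 5 equiv | 2.5 equiv | 10 equiv | 5 equiv | 5.00 equiv | 5.00 equiv (in portions, 2, over 5.0 h) | 5.00 equiv (fed, over 5.0 h) | 5.00 equiv |
| catalyst | 13 mol% | 13 mol% | 13 mol% | 13 mol% | 13 mol% | 13 mol% | 13 mol% | 13 mol% |
| temperature | −35 °C | −20 °C | −35 °C | −20 °C | −20 °C | −20 °C |  | −20 °C |
| remark | run made earlier | run made earlier | run made earlier | run made earlier | everything together at the start | first portion at the start, last at 5.0 h | the addition at −60 °C, then warmed to −20 °C; the feed brings no volume worth counting | all else is in the flask from the start; the feed brings no volume worth counting |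
| time |  |  |  |  | 25 h | 25 h | 25 h | 25 h |

| run | time / h | target / % | starting material / % |
|---|---|---|---|
| grey | 4.00 | 1.6 | 98.0 |
| grey | 10.0 | 4.0 | 95.8 |
| grey | 20.0 | 7.4 | 92.0 |
| grey | 48.0 | 16.8 | 83.4 |
| green | 8.00 | 44.6 | 55.1 |
| green | 15.0 | 61.4 | 39.4 |
| green | 25.0 | 72.8 | 26.7 |
| green | 30.0 | 76.9 | 24.0 |
| amber | 5.00 | 0.9 | 99.0 |
| amber | 12.0 | 2.4 | 97.4 |
| amber | 25.0 | 5.4 | 94.6 |
| amber | 60.0 | 11.2 | 89.0 |
| red | 8.00 | 42.9 | 57.2 |
| red | 15.0 | 59.0 | 40.7 |
| red | 25.0 | 70.9 | 29.0 |
| red | 30.0 | 74.9 | 24.9 |

(each reading ± 0.3 percentage points)

* the flask with the highest amount of target, in percent of the starting material charged ("all alike" if they lie within 1.5 percentage points) (Monday's / Saturday's / Friday's / Tuesday's / all alike)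
* final target, as a percentage of the starting material charged, in Monday's
* final target, as a percentage of the starting material charged, in Saturday's
* final target, as a percentage of the starting material charged, in Friday's
* final target, as a percentage of the starting material charged, in Tuesday's

- the earlier runs were read with a standard deviation of 0.3 percentage points

Which numbers must be known well? Near half conversion the target moves 30.0% of the charge per unit of clock. Friday's cold hours hardly count: even the warmer grey run reads K = 0.00379 h⁻¹, and 5.0 h at that K is worth 0.57 points. The amber run against the grey shows doubled second substrate leaving K at 0.00190 h⁻¹. The heavy number is therefore the slowing at −20 °C: the green run reads K = 0.0871 h⁻¹ at 2.5 equiv of second substrate, and between half that K and that K unchanged, the clock for Monday's reads from 55.9% to 72.8% target, a span of 17 points.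

So to that number. The red run reads K = 0.0800 h⁻¹, to be set beside the green 0.0871 h⁻¹. Taking K as proportional to catalyst and starting concentration and divided by a term linear in [second substrate], the pair gives a slope of 105 L mol⁻¹. Monday's K is then 0.0505 h⁻¹, and its clock is 1.26, the turnover clock, which reads 59.7% target.

The other flasks are corrections to that clock. Saturday's spends 5.0 h at the green K, so its clock is 1.45, giving 63.1%. Friday's loses those hours: 1.01, giving 53.9%. Tuesday's partner averages half its charge during the feed, so it loses half those hours: 1.14, giving 57.0%.

The forecast names Saturday's, with 60%, 63.5%, 54.3% and 57.3% in the order Monday's, Saturday's, Friday's, Tuesday's, a little above the figures here, and says of Tuesday's that “the partner feed starves early”.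

The flasks give 60.0%, 63.4%, 54.3% and 57.3% in that order, so Saturday's holds the most.

    starting material + coupling partner + catalyst → catalyst + target (k = 22000 L² mol⁻² h⁻¹, Ea = 36.0 kJ mol⁻¹)
    second substrate + coupling partner + catalyst → catalyst + second product (k = 101 L² mol⁻² h⁻¹, Ea = 47.0 kJ mol⁻¹)
    second substrate + catalyst ⇌ idle complex, settled at all times (K = 92.0 L mol⁻¹, ΔH = −57.0 kJ mol⁻¹)
    (constants at −20 °C)

The neighbour of Saturday's with 7.8 mol% catalyst runs the same clock scaled by its loading, 0.867, which reads 49.9%; that flask gives 50.2%. Saturday's itself is not at rest. Carried to 250 h, its clock reaches 12.8 and reads 96.6%. Second product stands at 1.79% of the starting charge at 25.0 h and 6.32% at 250 h, against a partner excess of 10.0%. Ten times the hours lift Saturday's target by 32 points to 95.2%, with 4.79% starting material still there.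

Readings and results were generated by integration on assumed constants; the scatter is artificial.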